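**One question.** Treat the 4 questions as one: what stopped the blue flask, and which addition undoes that stop?

the same everywhere: Z 0.80 M

|  | E | Q | temperature | remark | time |
|---|---|---|---|---|---|
| blue | 1 equiv | 0.080 M | 25 °C | the very flask that is asked about, followed so far |  |
| grey | 1 equiv | 0.12 M | 31 °C | run made earlier |  |
| flask | 1.00 equiv | 0.0800 M | 25 °C |  | 10 h |

blue run (percent of the Z charged)

| time / h | X / % |
|---|---|
| 2.00 | 54 |
| 4.00 | 54 |
| 6.00 | 57 |
| 8.00 | 57 |

grey run (percent of the Z charged)

| time / min | X / % |
|---|---|
| 2.00 | 21 |
| 4.00 | 29 |
| 10.0 | 44 |
| 25.0 | 49 |

(each reading ± 2 percentage points)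

- south-west: at 10 h add Z, 50.0 % of the amount charged, then wait 5.0 h
- south: change nothing and wait 5.0 h more
- south-east: at 10 h add E, 50.0 % of the amount charged, then wait 5.0 h
- north-west: at 10 h raise the temperature by 20 K, then wait 5.0 h

- X, in percent of the Z first charged, at 10 h
- the remedy with the largest gain of X, or "none" below 2 percentage points (south-west / south / south-east / north-west / none)
- X present, in percent of the Z first charged, after south-west
- X present, in percent of the Z first charged, after north-west

- additions leave the volume as it is
- a reading or a percentage of X counts all its forms, free or not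

**Main step.** Begin with Z + E → X by itself. Equal charges then allow X up to 100 % of Z. Yet the blue readings lie flat from 2.00 h, with a mean of 55.5 %, so blue holds 0.444 M of X from a charge of 0.80 M of E. Either the step balances against its reverse, or E has gone elsewhere.

**Adding Q.** Suppose Q takes E one for one, so that cE − cQ remains for Z, which in blue is 0.720 M. Grey holds 0.0400 M more Q, and its last reading lies 0.0520 M lower in X. That ratio, read as 1.30, carries a scatter of 2 percentage points per reading, and grey is hotter too. It suits the supposition but doesn't prove it.

**The rest.** Q still leaves 0.720 M of E against 0.444 M of X. A reverse step could hold that gap open, and so could a further loss of E beside the main step; the readings don't separate the two, so I commit to the further loss as a choice. Divide the two: 61.7 % is the E yield, the share of the E left by Q that ends as X. My reckoning takes E as the limiting reagent. Then I expect X to stay at 55.5 % at 10 h, and I expect waiting, more Z and heat to gain nothing. South-east should gain the E yield times its dose, 31 points.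

**The forecast.** It gives 56 % now, south-west as the remedy, 70 % after south-west and 40 % after north-west, reading the curves as a “reversible second-order approach to equilibrium”. On the remedy it differs from my reckoning.

**Result.** The blue flask gives 55.2 % at 10 h, and the best remedy is south-east.

    Z + E → X, rate k1*[Z]^2*[E] (k = 0.160 M⁻² min⁻¹, Ea = 65.0 kJ mol⁻¹)
    E + Q → L (k = 2.40 M⁻¹ min⁻¹, Ea = 59.0 kJ mol⁻¹)
    E → J (k = 0.0290 min⁻¹, Ea = 88.0 kJ mol⁻¹)
    D ⇌ X, rate k4*(cs4 - [X]) while solid is left; crystals form when [X] > cs4 (solubility = 0.280 M, k = 0.220 min⁻¹)
    (constants at 25 °C)

At 10.0 h, 0 % of the E stands free beside 44.8 % of the Z. South-west and north-west stay at 55.2 % and 55.2 %. South-east gains 16 points, about half of the 31 points reckoned from the E yield. For the flask with 0.600 equiv of E, the E yield gives 30.8 %, and that flask reaches 34.9 %.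

The data come from a simulation from invented constants; noise was put on by code.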